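**Retrosynthetic overview**

1. C13–C14 (last step): B-alkyl Suzuki–Miyaura coupling of the C12 vinyl group with (Z)-3-iodo-2-methylprop-2-en-1-ol; the free allylic OH arrives last, so no protecting group is used.
2. C3–C4: nickel-catalysed cross-electrophile coupling of a primary alkyl chloride with 3-bromofuran-2(5H)-one; the butenolide, the only ring, is bought preformed and attached here.
3. C10–C11, the C11 stereocentre and its CH2OAc: copper-catalysed enantioselective SN2′ substitution of (Z)-4-chlorobut-2-enyl acetate by the alkyl-9-BBN made from the C8–C10 allyl group.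
4. C7 (key step): lithiation–borylation, a stereospecific 1,2-metallate shift of allyl from boron to the carbenoid carbon of 4-chlorobutyl 2,4,6-triisopropylbenzoate (forms C7–C8, sets C7). A second 1,2-shift (ClCH2Li homologation) forms C7–C19, then B→O oxidation.
5. Order: C7 → C19 → acetate → C11 → butenolide → allylic alcohol arm.

Assumption: the SMILES is read as written (both stereocentres R; C14=C15 Z, chain cis to CH2OH). Locants: C1–C3 butenolide (C3 = α-carbon), C4–C6, C7 (stereocentre, C19 = its CH2O), C8–C10, C11 (stereocentre, C20 = its CH2O), C12–C13, C14=C15.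

**Route**

Step 1
Reactants: 1 4-chlorobutan-1-ol
Product: 2 4-chlorobutyl 2,4,6-triisopropylbenzoate
Conditions: 2,4,6-iPr3C6H2COCl (1.1 equiv), Et3N (1.5 equiv), DMAP (10 mol %), CH2Cl2, 40 °C
Reagents that add atoms: 2,4,6-triisopropylbenzoyl chloride, CC(C)c1cc(C(C)C)c(C(Cl)=O)c(C(C)C)c1
Why: Esterification of the primary alcohol with the hindered aroyl chloride gives the benzoate that directs α-lithiation and later serves as the leaving group.

Step 2
Reactants: 2 4-chlorobutyl 2,4,6-triisopropylbenzoate
Product: 5 (S)-2-(1-chlorohept-6-en-4-yl)-4,4,5,5-tetramethyl-1,3,2-dioxaborolane, via lithiated benzoate 3 (not isolated), via lithium boronate complex 4 (not isolated)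
Conditions: s-BuLi (1.3 equiv), (+)-sparteine (1.3 equiv), Et2O, −78 °C, 5 h; allyl-Bpin (1.5 equiv), −78 °C, 1 h; then 35 °C, 3 h
Reagents that add atoms: allylboronic acid pinacol ester, C=CCB1OC(C)(C)C(C)(C)O1
Why: Lithiation–borylation: sparteine-mediated enantioselective α-deprotonation gives configurationally stable (R)-3, borylation occurs with retention, and the allyl group then undergoes a stereospecific anionic 1,2-metallate shift from boron to carbon with inversion and loss of the benzoate, which forms C7–C8 and sets C7 (S in 5, the geometry that becomes 7R in the target).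

Step 3
Reactants: 5 (S)-2-(1-chlorohept-6-en-4-yl)-4,4,5,5-tetramethyl-1,3,2-dioxaborolane
Product: 7 (S)-2-(3-chloropropyl)pent-4-en-1-ol, via homologated boronic ester 6 (not isolated)
Conditions: BrCH2Cl (2 equiv), n-BuLi (1.8 equiv), THF, −78 °C to rt; then 2 M NaOH, 30% H2O2, 0 °C to rt
Reagents that add atoms: bromochloromethane, ClCBr; hydrogen peroxide, OO
Why: Matteson homologation: ClCH2Li adds to boron and the secondary alkyl group shifts 1,2 from boron to CH2 with retention at C7 (forms C7–C19), after which the oxidative 1,2-shift from boron to oxygen gives the primary alcohol without touching the stereocentre.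

Step 4
Reactants: 7 (S)-2-(3-chloropropyl)pent-4-en-1-ol
Product: 8 (S)-2-(3-chloropropyl)pent-4-en-1-yl acetate
Conditions: Ac2O, pyridine, DMAP (5 mol %), CH2Cl2, 0 °C to rt
Reagents that add atoms: acetic anhydride, CC(=O)OC(C)=O
Why: DMAP-catalysed acetylation of the primary alcohol installs the first acetate before any other hydroxyl group exists.

Step 5
Reactants: 9 (Z)-1,4-dichlorobut-2-ene
Product: 10 (Z)-4-chlorobut-2-en-1-yl acetate
Conditions: KOAc (1 equiv), 9 (3 equiv), n-Bu4NBr (5 mol %), MeCN, 60 °C; distil, recover 9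
Reagents that add atoms: potassium acetate, CC(=O)[O-].[K+]
Why: SN2 displacement of one allylic chloride by acetate; the excess of dichloride suppresses the diacetate and the Z geometry is not touched.

Step 6
Reactants: 8 (S)-2-(3-chloropropyl)pent-4-en-1-yl acetate; 10 (Z)-4-chlorobut-2-en-1-yl acetate
Product: 12 (2R,6R)-2-(3-chloropropyl)-6-ethenylheptane-1,7-diyl diacetate, via B-alkyl-9-BBN adduct 11 (not isolated)
Conditions: 9-BBN dimer (0.55 equiv), 1,4-dioxane, 60 °C, 1 h; then (CuOTf)2·C6H6 (5 mol %), DTBM-SEGPHOS (11 mol %, antipode giving 11R), EtOK (0.95 equiv), 10 (1.0 equiv), 15 °C, 16 h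
Reagents that add atoms: none
Why: Anti-Markovnikov hydroboration of the only alkene gives 11, whose ethoxide borate transfers the alkyl group to monovalent copper, and γ-selective SN2′ attack on the (Z)-allylic chloride under control of the chiral bisphosphine forms C10–C11, releases the vinyl group and sets C11 as R (copper-catalysed enantioselective allylic substitution with an alkylborane, catalyst-controlled because C7 is remote).

Step 7
Reactants: 12 (2R,6R)-2-(3-chloropropyl)-6-ethenylheptane-1,7-diyl diacetate; 13 3-bromofuran-2(5H)-one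
Product: 15 (2R,6R)-2-ethenyl-6-[3-(2-oxo-2,5-dihydrofuran-3-yl)propyl]heptane-1,7-diyl diacetate, via alkyl iodide 14 (not isolated)
Conditions: 13 (1.5 equiv), NiBr2(dme) (10 mol %), 4,4′-di-tert-butyl-2,2′-bipyridine (12 mol %), NaI (0.5 equiv), Zn (2 equiv), DMA, 60 °C
Reagents that add atoms: none
Why: Proposed new method: nickel-catalysed cross-electrophile coupling of an unactivated primary alkyl chloride with an α-bromobutenolide, a substrate pair for which it has not been shown; zerovalent nickel inserts into the activated C(sp2)–Br bond of 13, iodide converts the chloride into 14, halogen-atom abstraction by monovalent nickel gives the C4 radical, which is captured by the alkenylnickel bromide and released by reductive elimination from trivalent nickel to form C3–C4 with Zn as terminal reductant, the closest known reactions being nickel-catalysed reductive couplings of alkyl bromides with alkenyl bromides and of alkyl chlorides with aryl chlorides under halide co-catalysis, and no stereocentre is touched.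

Step 8
Reactants: 16 prop-2-yn-1-ol
Product: 18 (Z)-3-iodo-2-methylprop-2-en-1-ol, via alkenylmagnesium alkoxide 17 (not isolated)
Conditions: MeMgBr (2.5 equiv), CuI (10 mol %), THF, −10 °C to rt; then I2 (1.2 equiv), −10 °C to rt
Reagents that add atoms: methylmagnesium bromide, C[Mg]Br; iodine, II
Why: Copper-catalysed anti-carbomagnesiation of the propargylic alkoxide puts methyl on C2 and magnesium on C3 cis to the CH2O group through the five-membered chelate, and iodinolysis with retention gives only the Z iodide.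

Step 9
Reactants: 15 (2R,6R)-2-ethenyl-6-[3-(2-oxo-2,5-dihydrofuran-3-yl)propyl]heptane-1,7-diyl diacetate; 18 (Z)-3-iodo-2-methylprop-2-en-1-ol
Product: 20 (2R,6R)-2-[(3Z)-5-hydroxy-4-methylpent-3-en-1-yl]-6-[3-(2-oxo-2,5-dihydrofuran-3-yl)propyl]heptane-1,7-diyl diacetate, via B-alkyl-9-BBN adduct 19 (not isolated)
Conditions: 9-BBN dimer (0.7 equiv), THF, 0 °C to rt; then 18 (1.5 equiv), Pd(dppf)Cl2·CH2Cl2 (5 mol %), AsPh3 (10 mol %), K3PO4 (3 M aq, 3 equiv), DMF, rt
Reagents that add atoms: none
Why: 9-BBN adds only to the terminal vinyl group (the butenolide alkene is trisubstituted and electron-poor), and the B-alkyl Suzuki–Miyaura coupling proceeds with retention of the alkenyl iodide geometry to form C13–C14 and deliver the Z allylic alcohol with both stereocentres untouched.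

**Compound list**

1 | 4-chlorobutan-1-ol | OCCCCCl | starting material
2 | 4-chlorobutyl 2,4,6-triisopropylbenzoate | CC(C)c1cc(C(C)C)c(C(=O)OCCCCCl)c(C(C)C)c1 | intermediate
3 | (R)-4-chloro-1-lithiobutyl 2,4,6-triisopropylbenzoate (sparteine complex) | [Li][C@H](CCCCl)OC(=O)c1c(C(C)C)cc(C(C)C)cc1C(C)C | intermediate
4 | lithium (R)-allyl[4-chloro-1-(2,4,6-triisopropylbenzoyloxy)butyl](pinacolato)borate | C=CC[B-]1(OC(C)(C)C(C)(C)O1)[C@H](CCCCl)OC(=O)c1c(C(C)C)cc(C(C)C)cc1C(C)C.[Li+] | intermediate
5 | (S)-2-(1-chlorohept-6-en-4-yl)-4,4,5,5-tetramethyl-1,3,2-dioxaborolane | CC1(C)OB(OC1(C)C)[C@@H](CCCCl)CC=C | intermediate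
6 | (S)-2-[2-(3-chloropropyl)pent-4-en-1-yl]-4,4,5,5-tetramethyl-1,3,2-dioxaborolane | CC1(C)OB(OC1(C)C)C[C@@H](CCCCl)CC=C | intermediate
7 | (S)-2-(3-chloropropyl)pent-4-en-1-ol | OC[C@@H](CCCCl)CC=C | intermediate
8 | (S)-2-(3-chloropropyl)pent-4-en-1-yl acetate | CC(=O)OC[C@@H](CCCCl)CC=C | intermediate
9 | (Z)-1,4-dichlorobut-2-ene | ClC/C=C\CCl | starting material
10 | (Z)-4-chlorobut-2-en-1-yl acetate | CC(=O)OC/C=C\CCl | intermediate
11 | (R)-5-(9-borabicyclo[3.3.1]nonan-9-yl)-2-(3-chloropropyl)pentyl acetate | CC(=O)OC[C@@H](CCCCl)CCCB1C2CCCC1CCC2 | intermediate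
12 | (2R,6R)-2-(3-chloropropyl)-6-ethenylheptane-1,7-diyl diacetate | CC(=O)OC[C@@H](CCCCl)CCC[C@H](C=C)COC(C)=O | intermediate
13 | 3-bromofuran-2(5H)-one | O=C1OCC=C1Br | starting material
14 | (2R,6R)-2-ethenyl-6-(3-iodopropyl)heptane-1,7-diyl diacetate | CC(=O)OC[C@@H](CCCI)CCC[C@H](C=C)COC(C)=O | intermediate
15 | (2R,6R)-2-ethenyl-6-[3-(2-oxo-2,5-dihydrofuran-3-yl)propyl]heptane-1,7-diyl diacetate | CC(=O)OC[C@@H](CCCC1=CCOC1=O)CCC[C@H](C=C)COC(C)=O | intermediate
16 | prop-2-yn-1-ol | OCC#C | starting material
17 | bromomagnesium (Z)-3-(bromomagnesio)-2-methylprop-2-en-1-olate | Br[Mg]/C=C(/C)CO[Mg]Br | intermediate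
18 | (Z)-3-iodo-2-methylprop-2-en-1-ol | I/C=C(/C)CO | intermediate
19 | (2S,6R)-2-[2-(9-borabicyclo[3.3.1]nonan-9-yl)ethyl]-6-[3-(2-oxo-2,5-dihydrofuran-3-yl)propyl]heptane-1,7-diyl diacetate | CC(=O)OC[C@@H](CCCC1=CCOC1=O)CCC[C@H](CCB1C2CCCC1CCC2)COC(C)=O | intermediate
20 | (2R,6R)-2-[(3Z)-5-hydroxy-4-methylpent-3-en-1-yl]-6-[3-(2-oxo-2,5-dihydrofuran-3-yl)propyl]heptane-1,7-diyl diacetate | CC(=O)OC[C@@H](CCCC1=CCOC1=O)CCC[C@H](CC/C=C(/C)CO)COC(C)=O | target

**Step count**

Total: 9 steps. Longest linear sequence: 7 steps (1, 2, 3, 4, 6, 7, 9); steps 5 and 8 are side branches.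

**Steps most likely to fail, with fallbacks**

Step 7 (the proposed new step). Risks are sluggish activation of the alkyl chloride, hydrodebromination or dimerisation of 13, and reduction of the butenolide. The fallback uses known chemistry. It sets out from 12: Finkelstein exchange (NaI, acetone, reflux) gives 14 as an isolated compound, zinc insertion (Zn, LiCl, THF, 40 °C) gives [(4R,8R)-4,8-bis(acetoxymethyl)dec-9-en-1-yl]zinc iodide F6, and Negishi coupling of F6 with 13 (Pd(OAc)2, SPhos, THF, rt) comes back to the route at 15.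

Step 6. Risks are a lower ee with the acetoxymethyl-substituted allylic chloride, competing ionisation of the allylic acetate, and attack of ethoxide on the acetates; the ligand antipode for 11R has to be fixed on a first small run. The fallback changes the nucleophile and catalyst family from alkylborane/bisphosphine to dialkylzinc/phosphoramidite. It sets out from 8: hydroboration with Et2BH gives [(4R)-4-(acetoxymethyl)-7-chloroheptyl]diethylborane F4, boron–zinc exchange with Et2Zn gives bis[(4S)-4-(acetoxymethyl)-7-chloroheptyl]zinc F5, and CuBr·SMe2/binaphthol-phosphoramidite-catalysed enantioselective SN2′ substitution of 10 by F5 (THF, −40 °C) comes back at 12.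

Step 2. Risks are attack of s-BuLi on the chloride, four-membered ring closure of 3, and erosion of er. The fallback replaces the organolithium route by catalytic diboration. It sets out from 1: Swern oxidation gives 4-chlorobutanal F1 and Wittig methylenation (Ph3P=CH2, THF) gives 5-chloropent-1-ene F2. Enantioselective diboration of F2 (Pt(dba)3, TADDOL-derived phosphonite, B2pin2, THF, 60 °C) gives (R)-2,2'-(5-chloropentane-1,2-diyl)bis(4,4,5,5-tetramethyl-1,3,2-dioxaborolane) F3. Coupling of its primary C–B bond with vinyl bromide in the same flask (Pd(OAc)2, RuPhos, KOH, THF/H2O, 70 °C) comes back at 5.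

**Further compounds**

F1 | step 2 | 4-chlorobutanal | O=CCCCCl
F2 | step 2 | 5-chloropent-1-ene | C=CCCCCl
F3 | step 2 | (R)-2,2'-(5-chloropentane-1,2-diyl)bis(4,4,5,5-tetramethyl-1,3,2-dioxaborolane) | CC1(C)OB(OC1(C)C)[C@@H](CCCCl)CB1OC(C)(C)C(C)(C)O1
F4 | step 6 | [(4R)-4-(acetoxymethyl)-7-chloroheptyl]diethylborane | CC(=O)OC[C@@H](CCCCl)CCCB(CC)CC
F5 | step 6 | bis[(4S)-4-(acetoxymethyl)-7-chloroheptyl]zinc | CC(=O)OC[C@@H](CCCCl)CCC[Zn]CCC[C@H](CCCCl)COC(C)=O
F6 | step 7 | [(4R,8R)-4,8-bis(acetoxymethyl)dec-9-en-1-yl]zinc iodide | CC(=O)OC[C@@H](CCC[Zn]I)CCC[C@H](C=C)COC(C)=O
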